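**Retrosynthetic overview**
1. Target 18 ⇒ global MOM removal from flavanone 17. Ring C is closed last, by a catalyst-controlled oxa-Michael addition of 2'-hydroxychalcone 16, which sets C2.
2. Chalcone 16 ⇒ Claisen–Schmidt condensation of ring A acetophenone 13 with ring B aldehyde 15; 13 ⇒ ortho-acetylation of lavandulyl phenol 11.
3. Phenol 11 ⇒ reduction and Wittig opening of benzoxepinone 8. Opening this transient seven-membered lactone frees exactly the phenol oxygen that becomes O1 of the flavanone.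
4. Key disconnection: the ArCH2–CH bond of 8 ⇒ carbene-bound homoenolate of dienal 6 (its β-carbon made nucleophilic) plus ortho-quinone methide 7, released from sulfone 4. This sets the (R)-lavandulyl centre.
5. Ring order: rings A and B are bought; the transient lactone ring is formed in step 4 and opened in step 6; ring C is formed in step 10.

Assumption: 2,4-dihydroxy-5-methoxybenzaldehyde (14) is taken as a catalogue compound, and the named enantiomer of the chiral carbene catalyst is taken to give the drawn configurations (a model run decides; otherwise the mirror-image catalyst is used). The pseudo-enantiomer of the thiourea in step 10 is chosen by a model run so that C2 is formed as (S).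

**Step 1**
Reactants: 1 2,4,6-trihydroxybenzaldehyde
Product: 2 2-hydroxy-4,6-bis(methoxymethoxy)benzaldehyde
Conditions: MOMCl (2.2 equiv), iPr2NEt, CH2Cl2, 0 °C to rt
Reagents that add atoms: chloromethyl methyl ether (MOMCl), COCCl
Why: O-alkylation (MOM protection) takes the two non-chelated hydroxyls and leaves free the OH that is hydrogen-bonded to the formyl group, which marks the oxygen that later becomes O1.

**Step 2**
Reactants: 2 2-hydroxy-4,6-bis(methoxymethoxy)benzaldehyde
Product: 4 3,5-bis(methoxymethoxy)-2-[(4-methylbenzenesulfonyl)methyl]phenol, via salicyl alcohol 3 (not isolated)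
Conditions: NaBH4, THF/MeOH, 0 °C; then AcOH, TolSO2Na, rt
Reagents that add atoms: sodium 4-methylbenzenesulfinate, Cc1ccc(cc1)S(=O)[O-].[Na+]
Why: Borohydride reduction followed by SN1-type substitution of the very easily ionised 2-hydroxybenzyl alcohol by sulfinate gives the bench-stable sulfone, a base-triggered ortho-quinone methide precursor, without isolating the labile alcohol.

**Step 3**
Reactants: 5 methacrolein (2-methylprop-2-enal)
Product: 6 (2E)-4-methylpenta-2,4-dienal
Conditions: Ph3P=CHCHO, 5 (3 equiv), toluene, 80 °C; distillation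
Reagents that add atoms: (triphenylphosphoranylidene)acetaldehyde, O=CC=P(c1ccccc1)(c1ccccc1)c1ccccc1
Why: Wittig olefination with the formyl-stabilised ylide gives the (E)-dienal, and the excess of volatile methacrolein suppresses a second homologation.

**Step 4 (key step)**
Reactants: 4 3,5-bis(methoxymethoxy)-2-[(4-methylbenzenesulfonyl)methyl]phenol; 6 (2E)-4-methylpenta-2,4-dienal
Product: 8 (4S)-6,8-bis(methoxymethoxy)-4-(prop-1-en-2-yl)-4,5-dihydro-1-benzoxepin-2(3H)-one, via ortho-quinone methide 7 (not isolated)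
Conditions: 6 (1.5 equiv), (5aS,10bR)-2-mesityl-4,5a,6,10b-tetrahydroindeno[2,1-b][1,2,4]triazolo[4,3-d][1,4]oxazin-2-ium tetrafluoroborate (15 mol %), Cs2CO3 (2.2 equiv), THF, slow addition of 4, 0 °C to rt
Reagents that add atoms: none
Why: Proposed new method: Cs2CO3 eliminates sulfinate from 4 to give quinone methide 7 while the chiral carbene turns dienal 6 into an extended Breslow intermediate whose β-carbon (a homoenolate, reversed polarity) attacks the exocyclic CH2 of 7, and the acyl azolium so formed is closed by the phenoxide to the seven-membered lactone, so the catalyst-shielded face of the homoenolate sets C4 as (S), the future (R)-lavandulyl centre; the closest known reaction is the carbene-catalysed enantioselective formal [4+3] annulation of enals with ortho-quinone methides generated in situ, here extended to a β-isopropenyl dienal (β- versus δ-attack is the open point) and a sulfone precursor.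

**Step 5**
Reactants: 8 (4S)-6,8-bis(methoxymethoxy)-4-(prop-1-en-2-yl)-4,5-dihydro-1-benzoxepin-2(3H)-one
Product: 9 (4S)-6,8-bis(methoxymethoxy)-4-(prop-1-en-2-yl)-2,3,4,5-tetrahydro-1-benzoxepin-2-ol (both C2 epimers)
Conditions: iBu2AlH (1.1 equiv), CH2Cl2, −78 °C; aq. potassium sodium tartrate (KNaC4H4O6)
Reagents that add atoms: none
Why: Partial hydride reduction of the aryl lactone stops at the aluminium hemiacetal at −78 °C and gives the lactol on work-up, leaving the stereocentre untouched.

**Step 6**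
Reactants: 9 (4S)-6,8-bis(methoxymethoxy)-4-(prop-1-en-2-yl)-2,3,4,5-tetrahydro-1-benzoxepin-2-ol
Product: 11 3,5-bis(methoxymethoxy)-2-[(2R)-5-methyl-2-(prop-1-en-2-yl)hex-4-en-1-yl]phenol, via ring-opened hydroxy-aldehyde 10 (not isolated)
Conditions: iPrPPh3I (3 equiv), n-BuLi (3 equiv), THF, 0 °C; then 9, 0 °C to rt
Reagents that add atoms: isopropyltriphenylphosphonium iodide, CC(C)[P+](c1ccccc1)(c1ccccc1)c1ccccc1.[I-]
Why: Wittig olefination of the open hydroxy-aldehyde with the non-stabilised isopropylidene ylide (one extra equivalent is consumed by the phenol) builds the prenyl terminus and frees the phenol, and the stereocentre, being β to the aldehyde, cannot epimerise.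

**Step 7**
Reactants: 11 3,5-bis(methoxymethoxy)-2-[(2R)-5-methyl-2-(prop-1-en-2-yl)hex-4-en-1-yl]phenol
Product: 13 1-{2-hydroxy-4,6-bis(methoxymethoxy)-3-[(2R)-5-methyl-2-(prop-1-en-2-yl)hex-4-en-1-yl]phenyl}ethan-1-one, via bromomagnesium phenoxide 12 (not isolated)
Conditions: EtMgBr (1.0 equiv), Et2O, 0 °C; solvent switch to toluene; AcCl (1.1 equiv), rt
Reagents that add atoms: acetyl chloride, CC(Cl)=O
Why: Ortho-coordinated Friedel–Crafts acylation: in non-coordinating toluene the acyl chloride bound to the magnesium phenoxide is delivered to the only free ortho carbon and not to the para carbon, without a Lewis acid strong enough to harm the MOM ethers or the alkenes.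

**Step 8**
Reactants: 14 2,4-dihydroxy-5-methoxybenzaldehyde
Product: 15 5-methoxy-2,4-bis(methoxymethoxy)benzaldehyde
Conditions: MOMCl (3 equiv), K2CO3, acetone, reflux
Reagents that add atoms: chloromethyl methyl ether (MOMCl), COCCl
Why: O-alkylation (MOM protection) of both phenols, the chelated 2-OH included under these forcing conditions, prevents phenoxide deactivation of the aldehyde in the condensation.

**Step 9**
Reactants: 13 1-{2-hydroxy-4,6-bis(methoxymethoxy)-3-[(2R)-5-methyl-2-(prop-1-en-2-yl)hex-4-en-1-yl]phenyl}ethan-1-one; 15 5-methoxy-2,4-bis(methoxymethoxy)benzaldehyde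
Product: 16 (2E)-1-{2-hydroxy-4,6-bis(methoxymethoxy)-3-[(2R)-5-methyl-2-(prop-1-en-2-yl)hex-4-en-1-yl]phenyl}-3-[5-methoxy-2,4-bis(methoxymethoxy)phenyl]prop-2-en-1-one
Conditions: KOH (50% aq.), EtOH, rt, 24 h; neutral work-up
Reagents that add atoms: none
Why: Claisen–Schmidt aldol condensation, in which strong base holds the product as the open (E)-chalcone phenoxide and the remote stereocentre is not enolisable.

**Step 10**
Reactants: 16 the (2E)-chalcone of step 9
Product: 17 (2S)-2-[5-methoxy-2,4-bis(methoxymethoxy)phenyl]-5,7-bis(methoxymethoxy)-8-[(2R)-5-methyl-2-(prop-1-en-2-yl)hex-4-en-1-yl]-2,3-dihydro-4H-chromen-4-one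
Conditions: N-[3,5-bis(trifluoromethyl)phenyl]thiourea of 9-amino-9-deoxy-epi-quinidine or 9-amino-9-deoxy-epi-quinine (10 mol %; the pseudo-enantiomer that delivers 17), toluene, 0 °C
Reagents that add atoms: none
Why: Bifunctional organocatalytic intramolecular oxa-Michael addition, in which the quinuclidine deprotonates the 2'-OH while the thiourea binds the enone carbonyl so that the phenoxide attacks one face of the β-carbon under kinetic control and sets C2 as (S); the 6'-OMOM group favours ring closure, and any C2 epimer is a diastereomer that can be removed or recycled by base-mediated ring opening.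

**Step 11**
Reactants: 17 the tetra-MOM flavanone of step 10
Product: 18 (2S)-2-(2,4-dihydroxy-5-methoxyphenyl)-5,7-dihydroxy-8-[(2R)-5-methyl-2-(prop-1-en-2-yl)hex-4-en-1-yl]-2,3-dihydro-4H-chromen-4-one (CNP0323048.1)
Conditions: 3 M aq. HCl/MeOH (1:5), 45 °C, 1–2 h, monitored
Reagents that add atoms: none
Why: Acid-catalysed acetal exchange with methanol removes all four MOM groups; C2 is stable to dilute acid, and the short, mild exposure limits acid-catalysed addition of the 7-OH to the isopropenyl group.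

**Compound list**
1 | 2,4,6-trihydroxybenzaldehyde | O=Cc1c(O)cc(O)cc1O | starting material
2 | 2-hydroxy-4,6-bis(methoxymethoxy)benzaldehyde | O=Cc1c(O)cc(OCOC)cc1OCOC | intermediate
3 | 2-(hydroxymethyl)-3,5-bis(methoxymethoxy)phenol | OCc1c(O)cc(OCOC)cc1OCOC | intermediate (not isolated)
4 | 3,5-bis(methoxymethoxy)-2-[(4-methylbenzenesulfonyl)methyl]phenol | Cc1ccc(cc1)S(=O)(=O)Cc1c(O)cc(OCOC)cc1OCOC | intermediate
5 | methacrolein (2-methylprop-2-enal) | C=C(C)C=O | starting material
6 | (2E)-4-methylpenta-2,4-dienal | C=C(C)/C=C/C=O | intermediate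
7 | 3,5-bis(methoxymethoxy)-6-methylidenecyclohexa-2,4-dien-1-one | C=C1C(=O)C=C(OCOC)C=C1OCOC | intermediate (not isolated)
8 | (4S)-6,8-bis(methoxymethoxy)-4-(prop-1-en-2-yl)-4,5-dihydro-1-benzoxepin-2(3H)-one | C=C(C)[C@@H]1CC(=O)Oc2cc(OCOC)cc(OCOC)c2C1 | intermediate
9 | (4S)-6,8-bis(methoxymethoxy)-4-(prop-1-en-2-yl)-2,3,4,5-tetrahydro-1-benzoxepin-2-ol (both C2 epimers) | C=C(C)[C@@H]1CC(O)Oc2cc(OCOC)cc(OCOC)c2C1 | intermediate
10 | (3S)-3-{[2-hydroxy-4,6-bis(methoxymethoxy)phenyl]methyl}-4-methylpent-4-enal | C=C(C)[C@H](CC=O)Cc1c(O)cc(OCOC)cc1OCOC | intermediate (not isolated)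
11 | 3,5-bis(methoxymethoxy)-2-[(2R)-5-methyl-2-(prop-1-en-2-yl)hex-4-en-1-yl]phenol | C=C(C)[C@H](CC=C(C)C)Cc1c(O)cc(OCOC)cc1OCOC | intermediate
12 | bromomagnesium 3,5-bis(methoxymethoxy)-2-[(2R)-5-methyl-2-(prop-1-en-2-yl)hex-4-en-1-yl]phenoxide | C=C(C)[C@H](CC=C(C)C)Cc1c(O[Mg]Br)cc(OCOC)cc1OCOC | intermediate (not isolated)
13 | 1-{2-hydroxy-4,6-bis(methoxymethoxy)-3-[(2R)-5-methyl-2-(prop-1-en-2-yl)hex-4-en-1-yl]phenyl}ethan-1-one | C=C(C)[C@H](CC=C(C)C)Cc1c(O)c(C(C)=O)c(OCOC)cc1OCOC | intermediate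
14 | 2,4-dihydroxy-5-methoxybenzaldehyde | O=Cc1cc(OC)c(O)cc1O | starting material
15 | 5-methoxy-2,4-bis(methoxymethoxy)benzaldehyde | O=Cc1cc(OC)c(OCOC)cc1OCOC | intermediate
16 | (2E)-1-{2-hydroxy-4,6-bis(methoxymethoxy)-3-[(2R)-5-methyl-2-(prop-1-en-2-yl)hex-4-en-1-yl]phenyl}-3-[5-methoxy-2,4-bis(methoxymethoxy)phenyl]prop-2-en-1-one | C=C(C)[C@H](CC=C(C)C)Cc1c(O)c(C(=O)/C=C/c2cc(OC)c(OCOC)cc2OCOC)c(OCOC)cc1OCOC | intermediate
17 | (2S)-2-[5-methoxy-2,4-bis(methoxymethoxy)phenyl]-5,7-bis(methoxymethoxy)-8-[(2R)-5-methyl-2-(prop-1-en-2-yl)hex-4-en-1-yl]-2,3-dihydro-4H-chromen-4-one | C=C(C)[C@H](CC=C(C)C)Cc1c(OCOC)cc(OCOC)c2c1O[C@H](c1cc(OC)c(OCOC)cc1OCOC)CC2=O | intermediate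
18 | (2S)-2-(2,4-dihydroxy-5-methoxyphenyl)-5,7-dihydroxy-8-[(2R)-5-methyl-2-(prop-1-en-2-yl)hex-4-en-1-yl]-2,3-dihydro-4H-chromen-4-one | C=C(C)[C@H](CC=C(C)C)Cc1c(O)cc(O)c2c1O[C@H](c1cc(OC)c(O)cc1O)CC2=O | target

**Step count**
Total: 11 steps. Longest linear sequence: 9 steps (1, 2, 4, 5, 6, 7, 9, 10, 11); steps 3 and 8 are side branches.

**Three steps most likely to fail, with fallbacks**

Step 4 (key annulation). The dienal may react at its δ-carbon, the electron-rich quinone methide may dimerise, or the enantioselectivity may be low. The fallback makes the stereocentre at the α-carbon of an azolium enolate instead. It sets out from sulfone 4. Commercial 5-methylhex-4-enoic acid is converted with carbonyldiimidazole into 1-(1H-imidazol-1-yl)-5-methylhex-4-en-1-one F1. The same triazolium carbene and Cs2CO3 turn F1 into its azolium enolate, which adds to quinone methide 7 in a formal [4+2] annulation to give (3R)-5,7-bis(methoxymethoxy)-3-(3-methylbut-2-en-1-yl)-3,4-dihydro-2H-chromen-2-one F2. The lactone is opened with MeNH(OMe)·HCl and iPrMgCl to (2R)-2-{[2-hydroxy-4,6-bis(methoxymethoxy)phenyl]methyl}-N-methoxy-N,5-dimethylhex-4-enamide F3. MeMgBr then gives (3R)-3-{[2-hydroxy-4,6-bis(methoxymethoxy)phenyl]methyl}-6-methylhept-5-en-2-one F4. Non-basic methylenation with Cp2TiMe2 (toluene, 65 °C) converts the acetyl group into the isopropenyl group without epimerising the α-centre, and the sequence comes back to the route at phenol 11.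

Step 10 (asymmetric ring closure). The catalyst may give modest facial selectivity, and the oxa-Michael addition is reversible. The fallback fixes C2 by kinetic resolution. It sets out from chalcone 16. NaOAc in EtOH at reflux closes the ring without facial control and gives 17 together with its C2 epimer, (2R)-2-[5-methoxy-2,4-bis(methoxymethoxy)phenyl]-5,7-bis(methoxymethoxy)-8-[(2R)-5-methyl-2-(prop-1-en-2-yl)hex-4-en-1-yl]-2,3-dihydro-4H-chromen-4-one F7. Asymmetric transfer hydrogenation of the mixture with RuCl(p-cymene)[(R,R)-TsDPEN] and HCO2H/Et3N reduces the (2R)-ketone in the matched sense to (2R,4R)-2-[5-methoxy-2,4-bis(methoxymethoxy)phenyl]-5,7-bis(methoxymethoxy)-8-[(2R)-5-methyl-2-(prop-1-en-2-yl)hex-4-en-1-yl]-3,4-dihydro-2H-chromen-4-ol F8. The mismatched (2S)-ketone is left unreduced, the alkenes are untouched, and chromatography separates ketone from alcohol, so the sequence comes back to the route at flavanone 17.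

Step 7 (ortho-acetylation). O-acetylation or loss of a MOM group at magnesium may outrun C-acylation. The fallback brings the carbonyl carbon in as formaldehyde. It sets out from phenol 11. MgCl2, Et3N and paraformaldehyde in MeCN at reflux formylate only ortho to the free OH and give 2-hydroxy-4,6-bis(methoxymethoxy)-3-[(2R)-5-methyl-2-(prop-1-en-2-yl)hex-4-en-1-yl]benzaldehyde F5. MeMgBr (2.5 equiv, THF, −78 °C) adds to give 2-(1-hydroxyethyl)-3,5-bis(methoxymethoxy)-6-[(2R)-5-methyl-2-(prop-1-en-2-yl)hex-4-en-1-yl]phenol F6 as a mixture of carbinol epimers. MnO2 in CH2Cl2 oxidises the benzylic alcohol, and the sequence comes back to the route at acetophenone 13.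

**Further compounds**
F1 | step 4 | 1-(1H-imidazol-1-yl)-5-methylhex-4-en-1-one | CC(C)=CCCC(=O)n1ccnc1
F2 | step 4 | (3R)-5,7-bis(methoxymethoxy)-3-(3-methylbut-2-en-1-yl)-3,4-dihydro-2H-chromen-2-one | O=C1[C@H](CC=C(C)C)Cc2c(OCOC)cc(OCOC)cc2O1
F3 | step 4 | (2R)-2-{[2-hydroxy-4,6-bis(methoxymethoxy)phenyl]methyl}-N-methoxy-N,5-dimethylhex-4-enamide | CON(C)C(=O)[C@H](CC=C(C)C)Cc1c(O)cc(OCOC)cc1OCOC
F4 | step 4 | (3R)-3-{[2-hydroxy-4,6-bis(methoxymethoxy)phenyl]methyl}-6-methylhept-5-en-2-one | CC(=O)[C@H](CC=C(C)C)Cc1c(O)cc(OCOC)cc1OCOC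
F5 | step 7 | 2-hydroxy-4,6-bis(methoxymethoxy)-3-[(2R)-5-methyl-2-(prop-1-en-2-yl)hex-4-en-1-yl]benzaldehyde | C=C(C)[C@H](CC=C(C)C)Cc1c(O)c(C=O)c(OCOC)cc1OCOC
F6 | step 7 | 2-(1-hydroxyethyl)-3,5-bis(methoxymethoxy)-6-[(2R)-5-methyl-2-(prop-1-en-2-yl)hex-4-en-1-yl]phenol | C=C(C)[C@H](CC=C(C)C)Cc1c(O)c(C(C)O)c(OCOC)cc1OCOC
F7 | step 10 | (2R)-2-[5-methoxy-2,4-bis(methoxymethoxy)phenyl]-5,7-bis(methoxymethoxy)-8-[(2R)-5-methyl-2-(prop-1-en-2-yl)hex-4-en-1-yl]-2,3-dihydro-4H-chromen-4-one | C=C(C)[C@H](CC=C(C)C)Cc1c(OCOC)cc(OCOC)c2c1O[C@@H](c1cc(OC)c(OCOC)cc1OCOC)CC2=O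
F8 | step 10 | (2R,4R)-2-[5-methoxy-2,4-bis(methoxymethoxy)phenyl]-5,7-bis(methoxymethoxy)-8-[(2R)-5-methyl-2-(prop-1-en-2-yl)hex-4-en-1-yl]-3,4-dihydro-2H-chromen-4-ol | C=C(C)[C@H](CC=C(C)C)Cc1c(OCOC)cc(OCOC)c2c1O[C@@H](c1cc(OC)c(OCOC)cc1OCOC)C[C@H]2O
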